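The constants used here are invented, and the outcome is calculated.

The catalyst is conserved: free catalyst, its four intermediates and spent catalyst add up to the charge at each moment. A rate can therefore be reckoned as the catalyst still working, divided by the time one round takes.

substrate 18 mM; partner 21.6 mM; free catalyst 40 µM; impurity 41 µM

    substrate + free catalyst ⇌ catalyst intermediate A (K1 = 430 L mol⁻¹, k1 = 970 L mol⁻¹ h⁻¹)
    catalyst intermediate A → catalyst intermediate B (k2 = 99 h⁻¹)
    partner + catalyst intermediate B ⇌ catalyst intermediate C (K3 = 17 L mol⁻¹, k3 = 140 L mol⁻¹ h⁻¹)
    catalyst intermediate C ⇌ catalyst intermediate D (K4 = 1.3, k4 = 20 h⁻¹)
    catalyst intermediate D → free catalyst + product (k5 = 21 h⁻¹)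
    free catalyst + impurity → spent catalyst (k6 = 8500 L mol⁻¹ h⁻¹)

- apparent order in free catalyst when 5.0 % of the substrate are converted (percent change of the rate of making product for one percent more free catalyst charged)
- apparent order in partner when 5.0 % of the substrate are converted (percent change of the rate of making product for one percent more partner charged)

An even round would give each of the 5 working forms 20.0 % of the working catalyst, and that is the zero of the scale. The reckoning here takes partner at 20.7 mM, as it stands at 5.0 % conversion, and counts the backward steps. The stays per turnover then form a ladder: intermediate A 0.0101 h, intermediate D 0.0476 h, free catalyst 0.0617 h, intermediate C 0.0866 h, and intermediate B 0.591 h. One round lasts 0.797 h.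

Intermediate B, the resting state, thus takes 74.2 % of the round, more than the even share. This is the waiting share, the part of a round's time spent as intermediate B waiting for partner. Partner enters the stay of intermediate B and no other stay, and one percent more partner charged is slightly more than one percent of what remains. The reckoned order in partner is therefore 0.774.

The next rung is slower. Impurity as charged kills about 2.15 % of the working catalyst per round, so at that impurity level a working catalyst lasts about 1.55 d, longer than a round. Impurity and substrate compete for free catalyst, so impurity follows conversion rather than time: the fraction of impurity left is the fraction of substrate left raised to the selectivity factor 8.96. That kills 15.1 µM of catalyst by 5.0 % conversion and leaves 24.9 µM working; the relation has no term in the catalyst charge, so in this reckoning a little more catalyst charged adds to the working part. The reckoned order in free catalyst is 1.61.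

The forecast gives 1.6 for free catalyst, within 1.45 to 1.75, and 0.77 for partner, within 0.68 to 0.85, holding that “Intermediate B waiting for partner is the main resting state”.

The flask gives 1.6 in free catalyst and 0.77 in partner. With partner as charged, intermediate B reacts with partner at 73 d⁻¹, counted forward, slower than free catalyst reacts with substrate, 420 d⁻¹, or intermediate D releases product, 500 d⁻¹. At 1.25 d the flask holds 40.8 % of the catalyst charged as intermediate B, which is 74.3 % of the working forms. With twice the partner, the waiting share reckons the stay as intermediate B at half and the time factor at 0.629; that run reaches the same conversion in 0.628 of the time.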